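**Strategy.** The route rests on opening ring A at C1, the quaternary carbon bearing CH3, the prenyl CH2 and ring carbons C2 and C6, to an acyclic α-methyl-α-prenyl β-hydroxy imide. One operation makes it from a prenyl-substituted N-alkynyl 4-benzyloxazolidinone: methylcuprate syn-addition forms C1–CH3, oxygen insertion converts the alkenylcopper into a geometrically defined, fully substituted amide enolate, and acetaldehyde adds to form C1–C2. Because alkene geometry, not the size difference between CH3 and CH2, fixes C1, the key step exploits exactly this all-carbon centre flanked by two carbonyl carbons. The imide carbon becomes C6; C-acylation at C3 and Claisen closure complete ring A, which is then linked through CH2 to chromene ring B.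

Key step: step 4

Assumption: the aldehyde is taken to enter the enolate face left open when the carbamate C=O stays bound to the enolate metal (the facial sense of oxazolidinone imide enolate alkylations); on this model the (R) centre at C1 requires the (R)-4-benzyl auxiliary, which is used throughout, and its antipode would be substituted with no other change if the sense proved opposite; β-tricarbonyl compounds are drawn as one enol tautomer.

Step 1
Reactants: 1 prenyl bromide (1-bromo-3-methylbut-2-ene); 2 ethynylmagnesium bromide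
Product: 3 5-methylhex-4-en-1-yne
Conditions: CuCl (5 mol %), THF, 0 → 45 °C, 2 in excess
Reagents that add atoms: none
Why: Copper-catalysed allyl–alkynyl cross-coupling should give the skipped enyne by substitution at the unhindered primary carbon of the prenyl halide, and the volatile product is carried on as a solution.

Step 2
Reactants: 3 5-methylhex-4-en-1-yne
Product: 4 1-bromo-5-methylhex-4-en-1-yne
Conditions: NBS, AgNO3 (10 mol %), acetone, rt, dark
Reagents that add atoms: N-bromosuccinimide, O=C1CCC(=O)N1Br
Why: Silver-catalysed electrophilic bromination of the terminal alkyne through the silver acetylide should be much faster than attack of NBS on the trisubstituted alkene.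

Step 3
Reactants: 4 1-bromo-5-methylhex-4-en-1-yne; 5 (R)-4-benzyloxazolidin-2-one
Product: 6 (R)-4-benzyl-3-(5-methylhex-4-en-1-yn-1-yl)oxazolidin-2-one
Conditions: CuSO4·5H2O (10 mol %), 1,10-phenanthroline (20 mol %), K3PO4, toluene, 75 °C
Reagents that add atoms: none
Why: Copper-catalysed N-alkynylation (Ullmann-type C–N coupling) of an oxazolidinone with a bromoalkyne is the standard ynamide synthesis, and the insoluble mild base should leave the doubly activated CH2 of the skipped enyne untouched.

Step 4
Reactants: 6 (R)-4-benzyl-3-(5-methylhex-4-en-1-yn-1-yl)oxazolidin-2-one; 7 lithium dimethylcuprate; 8 acetaldehyde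
Product: 11 (R)-4-benzyl-3-[(2R,3R)-3-hydroxy-2-methyl-2-(3-methylbut-2-en-1-yl)butanoyl]oxazolidin-2-one, via lithium alkenyl(methyl)cuprate 9 (not isolated), via lithium amide enolate 10 (not isolated)
Conditions: 7 (1.3 equiv), Et2O, −40 °C; tBuOOLi (from tBuOOH + nBuLi), THF, −78 °C; 8 (3 equiv), −78 °C; aq NH4Cl at −78 °C
Reagents that add atoms: lithium tert-butyl peroxide, [Li+].[O-]OC(C)(C)C
Why: Me2CuLi adds syn across the C≡C bond with copper on the nitrogen-bearing carbon, where the carbamate C=O holds it, so that CH3 (new C1–CH3 bond) sits cis to Cu and the prenyl CH2 cis to N; tBuOOLi then inserts oxygen into the C–Cu bond with retention (1,2-metalate shift of the oxenoid) to give a single enolate geometry, and acetaldehyde adds through a closed six-membered transition state to form C1–C2. The closest known reaction type is the one-pot carbocupration–oxidation–aldol sequence of N-alkynyl oxazolidinones that delivers acyclic aldols with α-quaternary centres. No ring is closed. C1 is controlled by the enolate geometry, which decides on which side CH3 and CH2 lie, together with the (R)-benzyl group, which blocks one enolate face in the carbamate-chelated arrangement; the carbinol centre should follow from an equatorial aldehyde CH3 in the chair, and it is removed in step 5. The step needs regioselective carbometalation, stereoretentive oxidation and facial selectivity, which are secured by carbamate chelation, by the concerted oxygen transfer and by the auxiliary, without reliance on a size difference between CH3 and CH2. Excess acetaldehyde at −78 °C and a cold quench are meant to outrun aldehyde enolisation and retro-aldol cleavage.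

Step 5
Reactants: 11 (R)-4-benzyl-3-[(2R,3R)-3-hydroxy-2-methyl-2-(3-methylbut-2-en-1-yl)butanoyl]oxazolidin-2-one
Product: 12 (R)-4-benzyl-3-[(2R)-2-methyl-2-(3-methylbut-2-en-1-yl)-3-oxobutanoyl]oxazolidin-2-one
Conditions: Dess–Martin periodinane, CH2Cl2, 0 °C → rt
Reagents that add atoms: none
Why: Dess–Martin oxidation of the secondary alcohol under neutral conditions should give the methyl ketone without retro-aldol cleavage, and it erases the carbinol centre so that both carbinol epimers converge while the quaternary carbon cannot epimerise.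

Step 6
Reactants: 13 methyl 4-methyl-3-oxopentanoate
Product: 14 methyl 2-[2-(propan-2-yl)-1,3-dioxolan-2-yl]acetate
Conditions: HOCH2CH2OH, TsOH·H2O (cat.), toluene, reflux, Dean–Stark
Reagents that add atoms: ethylene glycol, OCCO
Why: Acid-catalysed ketalisation with azeotropic removal of water masks the ketone, so that the acyl donor made from this ester carries no acidic 1,3-dicarbonyl CH2.

Step 7
Reactants: 14 methyl 2-[2-(propan-2-yl)-1,3-dioxolan-2-yl]acetate
Product: 15 2-[2-(propan-2-yl)-1,3-dioxolan-2-yl]acetic acid
Conditions: LiOH·H2O, THF/MeOH/H2O, rt; then 1 M HCl to pH 4, 0 °C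
Reagents that add atoms: lithium hydroxide, [Li+].[OH-]
Why: Saponification of the methyl ester runs under basic conditions to which the dioxolane is inert, and brief cold acidification to pH 4 should free the acid without opening the ketal.

Step 8
Reactants: 15 2-[2-(propan-2-yl)-1,3-dioxolan-2-yl]acetic acid
Product: 16 1-(1H-benzotriazol-1-yl)-2-[2-(propan-2-yl)-1,3-dioxolan-2-yl]ethan-1-one
Conditions: 1H-benzotriazole, DCC, CH2Cl2, 0 °C → rt
Reagents that add atoms: 1H-benzotriazole, c1ccc2[nH]nnc2c1
Why: Carbodiimide coupling converts the acid under neutral conditions into the N-acylbenzotriazole, an isolable acyl donor established for C-acylation of magnesium enolates.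

Step 9
Reactants: 12 (R)-4-benzyl-3-[(2R)-2-methyl-2-(3-methylbut-2-en-1-yl)-3-oxobutanoyl]oxazolidin-2-one; 16 1-(1H-benzotriazol-1-yl)-2-[2-(propan-2-yl)-1,3-dioxolan-2-yl]ethan-1-one
Product: 17 (R)-4-benzyl-3-{(2R)-2-methyl-2-(3-methylbut-2-en-1-yl)-3,5-dioxo-6-[2-(propan-2-yl)-1,3-dioxolan-2-yl]hexanoyl}oxazolidin-2-one
Conditions: MgBr2·OEt2 (2.5 equiv), iPr2NEt (3 equiv), 16 (1.1 equiv), CH2Cl2, rt
Reagents that add atoms: none
Why: Soft enolisation of the only enolisable position, the acetyl CH3 (C3), by MgBr2 and a tertiary amine followed by C-acylation with the N-acylbenzotriazole is a crossed Claisen condensation that forms C3–C4 without exposing the imide to a strongly basic enolate, the ketone side of a β-keto imide being a known site of Lewis acid/amine enolisation.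

Step 10
Reactants: 17 (R)-4-benzyl-3-{(2R)-2-methyl-2-(3-methylbut-2-en-1-yl)-3,5-dioxo-6-[2-(propan-2-yl)-1,3-dioxolan-2-yl]hexanoyl}oxazolidin-2-one
Product: 19 (4R)-3,5-dihydroxy-4-methyl-4-(3-methylbut-2-en-1-yl)-2-(2-methylpropanoyl)cyclohexa-2,5-dien-1-one, via triketone imide 18 (not isolated)
Conditions: 1 M HCl, THF, rt; extractive work-up; then MgBr2·OEt2 (3 equiv), iPr2NEt (4 equiv), CH2Cl2, 0 → 40 °C; dilute HCl wash
Reagents that add atoms: water, O
Why: Acid hydrolysis unmasks the third ketone and the magnesium enolate of the outer 1,3-diketone carbon (C5) then attacks the chelate-activated exocyclic imide carbonyl (C6) in a 6-exo-trig Dieckmann-type Claisen cyclisation that expels the oxazolidinone, the metal-templated mode known from triketo ester to acylphloroglucinol closures, while the quaternary C1 is untouched and the isobutyryl group on C5 keeps C2 and C6 distinct.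

Step 11
Reactants: 20 phlorisobutyrophenone (1-(2,4,6-trihydroxyphenyl)-2-methylpropan-1-one); 21 3-chloro-3-methylbut-1-yne
Product: 22 1-{2,6-dihydroxy-4-[(2-methylbut-3-yn-2-yl)oxy]phenyl}-2-methylpropan-1-one
Conditions: CuCl2·2H2O (0.5 mol %), DBU (1.2 equiv), MeCN, 0 °C
Reagents that add atoms: none
Why: Copper-catalysed O-propargylation of phenols with a tertiary propargylic chloride (via a copper allenylidene) should take place at the most acidic, non-chelated 4-OH, since the two hydroxyls flanking the ketone are tied up in hydrogen bonds.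

Step 12
Reactants: 22 1-{2,6-dihydroxy-4-[(2-methylbut-3-yn-2-yl)oxy]phenyl}-2-methylpropan-1-one
Product: 23 1-(5,7-dihydroxy-2,2-dimethyl-2H-chromen-6-yl)-2-methylpropan-1-one
Conditions: o-xylene, 140 °C
Reagents that add atoms: none
Why: Aromatic propargyl Claisen rearrangement, enolisation, 1,5-hydrogen shift and oxa-6π electrocyclisation convert the aryl dimethylpropargyl ether into the 2,2-dimethylchromene with the ether oxygen as ring oxygen, so the acyl group ends up at C6 between both hydroxyls and only C8 stays free.

Step 13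
Reactants: 23 1-(5,7-dihydroxy-2,2-dimethyl-2H-chromen-6-yl)-2-methylpropan-1-one
Product: 24 1-{8-[(dimethylamino)methyl]-5,7-dihydroxy-2,2-dimethyl-2H-chromen-6-yl}-2-methylpropan-1-one
Conditions: Eschenmoser's salt (Me2N=CH2 iodide, 1.1 equiv), CH2Cl2, rt; aq NaHCO3
Reagents that add atoms: N,N-dimethylmethyleneiminium iodide, C=[N+](C)C.[I-]
Why: Mannich aminomethylation with the preformed iminium salt should occur at C8, the only free ring position, which is activated by an ortho and a para hydroxyl.

Step 14
Reactants: 19 (4R)-3,5-dihydroxy-4-methyl-4-(3-methylbut-2-en-1-yl)-2-(2-methylpropanoyl)cyclohexa-2,5-dien-1-one; 24 1-{8-[(dimethylamino)methyl]-5,7-dihydroxy-2,2-dimethyl-2H-chromen-6-yl}-2-methylpropan-1-one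
Product: 25 (4R)-6-{[5,7-dihydroxy-2,2-dimethyl-6-(2-methylpropanoyl)-2H-chromen-8-yl]methyl}-3,5-dihydroxy-4-methyl-4-(3-methylbut-2-en-1-yl)-2-(2-methylpropanoyl)cyclohexa-2,5-dien-1-one (CNP0319758.1)
Conditions: 24 (1.2 equiv), 1,4-dioxane, 85 °C, argon sweep
Reagents that add atoms: none
Why: The acidic trione protonates the Mannich base, which on heating loses Me2NH to an o-quinone methide that is captured at carbon by C3 of the trione (Michael addition, the classical Mannich-base route to methylene-bridged acylphloroglucinols), and only the cross product can form because C8 of ring B and C3 of ring A are the sole free positions.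

**Compound list**

1 | prenyl bromide (1-bromo-3-methylbut-2-ene) | CC(C)=CCBr | starting material
2 | ethynylmagnesium bromide | C#C[Mg]Br | starting material
3 | 5-methylhex-4-en-1-yne | CC(C)=CCC#C | intermediate
4 | 1-bromo-5-methylhex-4-en-1-yne | CC(C)=CCC#CBr | intermediate
5 | (R)-4-benzyloxazolidin-2-one | O=C1N[C@H](Cc2ccccc2)CO1 | starting material
6 | (R)-4-benzyl-3-(5-methylhex-4-en-1-yn-1-yl)oxazolidin-2-one | CC(C)=CCC#CN1C(=O)OC[C@H]1Cc1ccccc1 | intermediate
7 | lithium dimethylcuprate | [Li+].C[Cu-]C | starting material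
8 | acetaldehyde | CC=O | starting material
9 | lithium [(1E)-1-[(4R)-4-benzyl-2-oxo-1,3-oxazolidin-3-yl]-2,5-dimethylhexa-1,4-dien-1-yl](methyl)cuprate | [Li+].C[Cu-]/C(N1C(=O)OC[C@H]1Cc1ccccc1)=C(\C)CC=C(C)C | intermediate
10 | lithium (1E)-1-[(4R)-4-benzyl-2-oxo-1,3-oxazolidin-3-yl]-2,5-dimethylhexa-1,4-dien-1-olate | [Li+].[O-]/C(N1C(=O)OC[C@H]1Cc1ccccc1)=C(\C)CC=C(C)C | intermediate
11 | (R)-4-benzyl-3-[(2R,3R)-3-hydroxy-2-methyl-2-(3-methylbut-2-en-1-yl)butanoyl]oxazolidin-2-one | CC(C)=CC[C@](C(=O)N1C(=O)OC[C@H]1Cc1ccccc1)(C)[C@@H](C)O | intermediate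
12 | (R)-4-benzyl-3-[(2R)-2-methyl-2-(3-methylbut-2-en-1-yl)-3-oxobutanoyl]oxazolidin-2-one | CC(C)=CC[C@](C(=O)N1C(=O)OC[C@H]1Cc1ccccc1)(C)C(C)=O | intermediate
13 | methyl 4-methyl-3-oxopentanoate | COC(=O)CC(=O)C(C)C | starting material
14 | methyl 2-[2-(propan-2-yl)-1,3-dioxolan-2-yl]acetate | COC(=O)CC1(C(C)C)OCCO1 | intermediate
15 | 2-[2-(propan-2-yl)-1,3-dioxolan-2-yl]acetic acid | OC(=O)CC1(C(C)C)OCCO1 | intermediate
16 | 1-(1H-benzotriazol-1-yl)-2-[2-(propan-2-yl)-1,3-dioxolan-2-yl]ethan-1-one | O=C(CC1(C(C)C)OCCO1)n1nnc2ccccc12 | intermediate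
17 | (R)-4-benzyl-3-{(2R)-2-methyl-2-(3-methylbut-2-en-1-yl)-3,5-dioxo-6-[2-(propan-2-yl)-1,3-dioxolan-2-yl]hexanoyl}oxazolidin-2-one | CC(C)=CC[C@](C(=O)N1C(=O)OC[C@H]1Cc1ccccc1)(C)C(=O)CC(=O)CC1(C(C)C)OCCO1 | intermediate
18 | (R)-4-benzyl-3-[(2R)-2,8-dimethyl-2-(3-methylbut-2-en-1-yl)-3,5,7-trioxononanoyl]oxazolidin-2-one | CC(C)=CC[C@](C(=O)N1C(=O)OC[C@H]1Cc1ccccc1)(C)C(=O)CC(=O)CC(=O)C(C)C | intermediate
19 | (4R)-3,5-dihydroxy-4-methyl-4-(3-methylbut-2-en-1-yl)-2-(2-methylpropanoyl)cyclohexa-2,5-dien-1-one (ring A trione, one enol tautomer) | CC(C)=CC[C@]1(C)C(O)=CC(=O)C(C(=O)C(C)C)=C1O | intermediate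
20 | phlorisobutyrophenone (1-(2,4,6-trihydroxyphenyl)-2-methylpropan-1-one) | CC(C)C(=O)c1c(O)cc(O)cc1O | starting material
21 | 3-chloro-3-methylbut-1-yne | CC(C)(Cl)C#C | starting material
22 | 1-{2,6-dihydroxy-4-[(2-methylbut-3-yn-2-yl)oxy]phenyl}-2-methylpropan-1-one | CC(C)C(=O)c1c(O)cc(OC(C)(C)C#C)cc1O | intermediate
23 | 1-(5,7-dihydroxy-2,2-dimethyl-2H-chromen-6-yl)-2-methylpropan-1-one | CC(C)C(=O)c1c(O)cc2OC(C)(C)C=Cc2c1O | intermediate
24 | 1-{8-[(dimethylamino)methyl]-5,7-dihydroxy-2,2-dimethyl-2H-chromen-6-yl}-2-methylpropan-1-one | CC(C)C(=O)c1c(O)c(CN(C)C)c2OC(C)(C)C=Cc2c1O | intermediate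
25 | (4R)-6-{[5,7-dihydroxy-2,2-dimethyl-6-(2-methylpropanoyl)-2H-chromen-8-yl]methyl}-3,5-dihydroxy-4-methyl-4-(3-methylbut-2-en-1-yl)-2-(2-methylpropanoyl)cyclohexa-2,5-dien-1-one (CNP0319758.1) | CC(C)=CC[C@]1(C)C(O)=C(Cc2c(O)c(C(=O)C(C)C)c(O)c3c2OC(C)(C)C=C3)C(=O)C(C(=O)C(C)C)=C1O | target

**Step count and risk**

Total step count: 14. Longest linear sequence: 8 steps (steps 1, 2, 3, 4, 5, 9, 10, 14).

The three steps most likely to fail:

Step 4 (key step). What may go wrong: the cuprate may add slowly or lose regiocontrol if carbamate chelation is not maintained, the oxenoid may oxidise the enolate further, acetaldehyde may be enolised by the basic mixture, the aldolate may revert on warming, or the aldehyde may enter on the other enolate face. The fallback sets out from prenyl bromide 1 and comes back at 19. Ethyl 2-methyl-3-oxobutanoate is condensed with tert-butyl valinate (one enantiomer, chosen with the alkylation solvent to deliver (R)-F3; TsOH, benzene, Dean–Stark) to the chiral enamino ester F1. Its lithiated form (LDA, −78 °C) is alkylated with 1 in the solvent regime (toluene with HMPA, or THF alone) that steers this class of chiral-enamine alkylation to the required enantiomer, which gives the imino ester F2. Mild aqueous acid then releases the keto ester F3 and the amino ester. F3 is C-acylated with 16 under the conditions of step 9 to the ketal diketo ester F4. Treatment with 1 M HCl and then NaOEt in EtOH unmasks and cyclises it through the triketo ester F5 to 19 by a classical ester Dieckmann closure. This replaces the alkyne chemistry by auxiliary-controlled alkylation of an α-methyl β-keto ester.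

Step 10. What may go wrong: closure at the hindered exocyclic carbonyl may be outrun by attack of the inner enolate (C3 or its oxygen) on the carbamate carbonyl, which opens the auxiliary ring, or by O-acylation to a pyrandione; the same neighbouring carbonyl could also erode step 9. The fallback sets out from 11 and comes back at 19. LiOH/H2O2 (THF/H2O, 0 °C) removes the auxiliary at the aldol stage to give the hydroxy acid F6, and TMSCHN2 gives the hydroxy methyl ester F7. Dess–Martin oxidation gives the keto ester F8, and soft-enolisation acylation with 16 gives the ketal diketo ester F9. Treatment with 1 M HCl and then NaOMe in MeOH closes ring A through the triketo ester F10. An ester offers no second electrophilic carbonyl, so only the C5–C6 closure is possible.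

Step 14. What may go wrong: amine loss to the quinone methide may be too slow at a tolerable temperature, the quinone methide may self-condense, or the methylene bridge may scramble by retro-Michael exchange on prolonged heating. The fallback sets out from 23 and comes back at 25. Vilsmeier–Haack formylation of 23 (POCl3, DMF, then aqueous NaOAc) at C8 gives the chromene aldehyde F11. Three-component reductive alkylation of 19 with F11, L-proline (catalytic) and Hantzsch ester in CH2Cl2 at rt then forms the bridge by Knoevenagel condensation and transfer hydrogenation of the alkylidene trione.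

Further compounds

F1 | step 4 | ethyl (2Z)-3-[(1-tert-butoxy-3-methyl-1-oxobutan-2-yl)amino]-2-methylbut-2-enoate (configuration of the valinate not encoded in the SMILES of F1 and F2) | CCOC(=O)/C(C)=C(C)\NC(C(C)C)C(=O)OC(C)(C)C
F2 | step 4 | ethyl (2R)-3-[(1-tert-butoxy-3-methyl-1-oxobutan-2-yl)imino]-2-methyl-2-(3-methylbut-2-en-1-yl)butanoate | CC(C)=CC[C@](C(=O)OCC)(C)C(C)=NC(C(C)C)C(=O)OC(C)(C)C
F3 | step 4 | ethyl (2R)-2-acetyl-2,5-dimethylhex-4-enoate | CC(C)=CC[C@](C(=O)OCC)(C)C(C)=O
F4 | step 4 | ethyl (2R)-2-methyl-2-(3-methylbut-2-en-1-yl)-3,5-dioxo-6-[2-(propan-2-yl)-1,3-dioxolan-2-yl]hexanoate | CC(C)=CC[C@](C(=O)OCC)(C)C(=O)CC(=O)CC1(C(C)C)OCCO1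
F5 | step 4 | ethyl (2R)-2,8-dimethyl-2-(3-methylbut-2-en-1-yl)-3,5,7-trioxononanoate | CC(C)=CC[C@](C(=O)OCC)(C)C(=O)CC(=O)CC(=O)C(C)C
F6 | step 10 | (2R,3R)-3-hydroxy-2-methyl-2-(3-methylbut-2-en-1-yl)butanoic acid | CC(C)=CC[C@](C(=O)O)(C)[C@@H](C)O
F7 | step 10 | methyl (2R,3R)-3-hydroxy-2-methyl-2-(3-methylbut-2-en-1-yl)butanoate | CC(C)=CC[C@](C(=O)OC)(C)[C@@H](C)O
F8 | step 10 | methyl (2R)-2-acetyl-2,5-dimethylhex-4-enoate | CC(C)=CC[C@](C(=O)OC)(C)C(C)=O
F9 | step 10 | methyl (2R)-2-methyl-2-(3-methylbut-2-en-1-yl)-3,5-dioxo-6-[2-(propan-2-yl)-1,3-dioxolan-2-yl]hexanoate | CC(C)=CC[C@](C(=O)OC)(C)C(=O)CC(=O)CC1(C(C)C)OCCO1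
F10 | step 10 | methyl (2R)-2,8-dimethyl-2-(3-methylbut-2-en-1-yl)-3,5,7-trioxononanoate | CC(C)=CC[C@](C(=O)OC)(C)C(=O)CC(=O)CC(=O)C(C)C
F11 | step 14 | 5,7-dihydroxy-2,2-dimethyl-6-(2-methylpropanoyl)-2H-chromene-8-carbaldehyde | CC(C)C(=O)c1c(O)c(C=O)c2OC(C)(C)C=Cc2c1O
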